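A percentage point is a different amount of solid substrate in each flask: a point of the blue charge is twice a point of the charge in the asked flask, so I put the earlier runs on the flask's own scale before comparing them.

| flask | solid substrate | partner | capture agent | free catalyst | remark | time |
|---|---|---|---|---|---|---|
| violet | 0.070 M | 0.95 equiv | 2.8 mM | 0.33 mol% | run made earlier |  |
| blue | 0.28 M | 0.95 equiv | 2.8 mM | 0.33 mol% | run made earlier |  |
| red | 0.14 M | 0.95 equiv | 2.8 mM | 0.49 mol% | run made earlier |  |
| flask | 0.14 M | 0.950 equiv | 2.80 mM | 0.33 mol% |  | 2.5 d |

| run | time / d | solid substrate / % | target / % |
|---|---|---|---|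
| violet | 0.333 | 95 | 0 |
| violet | 0.625 | 88 | 2 |
| violet | 1.04 | 85 | 10 |
| violet | 1.25 | 81 | 9 |
| violet | 1.67 | 77 | 13 |
| violet | 2.00 | 80 | 19 |
| violet | 2.50 | 69 | 18 |
| blue | 0.333 | 100 | 3 |
| blue | 0.625 | 98 | 7 |
| blue | 1.04 | 97 | 2 |
| blue | 1.25 | 95 | 4 |
| blue | 1.67 | 90 | 5 |
| blue | 2.00 | 93 | 8 |
| blue | 2.50 | 89 | 10 |
| red | 0.208 | 98 | 3 |
| red | 0.625 | 97 | 4 |
| red | 1.25 | 91 | 10 |
| red | 1.67 | 86 | 11 |
| red | 2.50 | 82 | 14 |

(each reading ± 2 percentage points)

- as a solid, counted per litre of solution: solid substrate
- the numbers in the tables scatter with a standard deviation of 2 percentage points
- at the start none of the solid substrate is in solution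
- what has only dissolved of solid substrate counts as not reacted
- starting material means what is dissolved; the solid is not counted in it

1. part of the solid substrate that has turned into other species by 2.5 d (what has only dissolved does not count)
2. the target standing at 2.5 d, as a percentage of the solid substrate charged
3. the starting material standing at 2.5 d, as a percentage of the solid substrate charged

As the zero of my scale I took the case in which the solid feeds the flasks at one pace, whatever their charge. The blue run holds the most catalyst per litre and lost the most solid per litre, so I took its loss as that pace. Its last reading, expressed as a fraction of the flask's charge, gives 22.0%, my feed ceiling, a mass-transfer limit read from one reading and uncertain by 4 percentage points.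

I then followed the flask through the readings. At first nothing is dissolved, so I read dissolving as the opening step: the violet run shows 95% solid substrate and 0% target at 0.333 d. In the middle, the target follows the falling solid: the red run, at the flask's charge, reads 91% and 10% at 1.25 d.

By the end the runs separate. The violet run used 70.5% of the ceiling and the red run 81.8%. The mean of their catalyst per litre is 0.992 of the flask's, so I took the mean share, 76.1%, which means 16.7% of the charge lost. The red run's last readings leave 4 points of lost solid that is not target, so I expected about 12.7% target, and I read that gap as starting material.

The forecast, on a different ground from mine, “Target formed scales roughly with the square root of catalyst concentration”, gave 14.5% conversion, 12.5% target and 2.4% starting material.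

The flask gave 15.6% conversion, 15.4% target and 2.05% starting material, with 82.4% solid substrate left.

    catalyst intermediate A ⇌ catalyst intermediate B (K = 0.442, k = 852 /h)
    partner + catalyst intermediate B → catalyst intermediate C (k = 269 /M/h)
    catalyst intermediate C + capture agent → trapped intermediate (k = 121 /M/h)
    starting material + free catalyst → catalyst intermediate A (k = 590 /M/h)
    solid substrate ⇌ starting material, rate k5*(cs5 - [starting material]) while solid is left; crystals form when [starting material] > cs5 (solubility = 11.0 mM, k = 0.0461 /h)
    catalyst intermediate C → free catalyst + target (k = 33.6 /h)

The flask thus lost 17.6% of its charge, 80.1% of the feed ceiling of 22.0%. A neighbouring flask has the same charge of solid substrate, so the same ceiling, but 1.3 mol% free catalyst. It stood at 79.3% solid substrate at 2.50 d, a loss of 20.7%, which is 94.3% of the ceiling, a larger share than the flask's. Its target reached 20.1%, and its starting material stood at 0.393%.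

All runs stem from a simulated flask with made-up constants; the scatter is artificial.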